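(The runs were generated by integration with constants of no real substance.)

If you want to know what the flask below gives before spending material on it, reckon from the two earlier runs.

all flasks: Ja 0.20 M
- Wednesday's: Jb 1.4 equiv; run made earlier
- Friday's: Jb 2.2 equiv; run made earlier
- flask: Jb 1.00 equiv; time 2.5 h; volume of the second phase over the first 2.0

- Wednesday's (time / h: Jd / %, Jg / %, Ja / %): 0.417: 15, 8, 83; 0.833: 32, 22, 67; 1.33: 44, 34, 54; 1.50: 46, 36, 51; 2.00: 53, 40, 42; 2.50: 61, 50, 31; 3.00: 63, 50, 25
- Friday's (time / h: Jd / %, Jg / %, Ja / %): 0.417: 25, 15, 75; 0.833: 45, 35, 55; 1.33: 59, 47, 35; 1.50: 63, 53, 31; 2.00: 73, 61, 23; 2.50: 78, 67, 18; 3.00: 79, 71, 16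

(readings scatter by 1.5 percentage points)

* Jd and Je and Jg together at 2.5 h, in percent of the Ja charged
* concentration of Jd in solution at 2.5 h, in percent of saturation

- amounts and yields of Jd count Je and Jg too
- in the second phase: Jb, Je; everything else is in the first
- charges count per volume of the first phase; a concentration in a rate is the amount of a species over the volume of its own phase; every rate counts per litre of the first phase
- given per volume of solution although it is solid: Jg
- the earlier runs hold the two phases in the same ratio of volumes as the flask asked about

My first estimate takes the loss of Ja as second order in Ja and Jb. With amounts in units of the Ja charged, the readings at 2.50 h give a mean constant of 0.454 /h, so at equal charges the flask should lose 53.2% of its Ja by 2.5 h.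

The objection is that Ja lost need not be product. The Jd column counts Je and Jg too, so Ja plus Jd should return the charge, yet this mass balance falls short. Wednesday's run misses by 8.00% at 2.50 h and 12.0% at 3.00 h, Friday's by 4.00% and 5.00%. Divide these four gaps by their times, pooled, and you have the leak, the share of the charge that vanishes from both columns per hour: 0.0264 /h.

Could that be scatter? One gap scatters by 2.1 percentage points, and the four average 7.25%, so I keep it. Should the two runs be pooled, when Wednesday's gaps look wider? Jd minus Jg, the part not in crystals, reads 11.0% at 2.50 h in Wednesday's run and 11.0% in Friday's. If the leak draws on that part, the two runs should lose alike, so I pool them, though the flask may run nearer Wednesday's. My estimate for the flask is Ja lost minus leak times time, 46.6%.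

The forecast says 51% (46% to 56%) and 101% of saturation (93% to 112%), holding that “The small shortfall is Je”. My figure stands below its y.

The flask gives 45.0%, with [Jd] at 107% of saturation.

    Jc ⇌ Jb, rate k1*([Jc] - [Jb]/K1) per volume of the first phase (partition coefficient = 0.570, kL = 9.70 × 10⁻⁴ /s)
    Ja + Jc ⇌ Jd (K = 12.0 /M, k = 0.00160 /M/s)
    Jd ⇌ Je, rate k3*([Jd] - [Je]/K3) per volume of the first phase (partition coefficient = 0.740, kL = 3.20 × 10⁻⁴ /s)
    Jd → Jf (k = 1.60 × 10⁻⁴ /s)
    Jg ⇌ Jd, rate k5*(cs5 - [Jd]) while solid is left; crystals form when [Jd] > cs5 (solubility = 8.30 mM, k = 0.00670 /s)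

In the flask at 2.5 h, Ja stands at 48.5% and Jf at 6.49%, where the leak reckons 6.60%. Now take the neighbouring flask, the same charge left until 4.0 h. The leak gives 10.6% there, and with 37.5% of Ja left, the balance leaves 51.9% for Jd with Je and Jg. That neighbouring flask holds 10.2% of Jf and gives 52.3%.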